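**Plan**
1. Retrosynthesis: cut C12–C13 (B-alkyl Suzuki–Miyaura coupling), then C6–C7 and C8–C9 together (three-component radical annulation of a ring A iodide with propyne), then C2=C3 (ring-closing metathesis), then C5–C10 (Ireland–Claisen rearrangement).
2. Forward: an acyclic allylic ester gives the C5–C10 bond, metathesis closes ring A, dihydroxylation and acetylation follow, the annulation closes ring B, and the C13–C15 unit is joined last.
3. Enabling feature: the C7=C8(CH3) olefin of ring B lies between the C6 methylene and the C9 methine, which sit trans on C5 and C10 of ring A. This is the retron of a propyne unit inserted between a C6 radical and a C9 radical acceptor (an allyl sulfone, lost in the same step).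
4. Stereochemistry: the C11 carbinol (CBS reduction) is transferred to C5 and C10 through the chair Claisen transition state; ring A then directs OsO4 (C2, C3) and the chair-like radical closure (C9).
5. Olefin geometry: C9=C11 from carboalumination and the Claisen step; C13=C14 from an (E)-enol triflate coupled with retention.

Key step: step 11

Remark (numbering): labdane numbering is used for all intermediates (ring A = C1–C5, C10; ring B = C5–C10; side chain C11–C15).
Remark (assumption): in the CBS reduction the trisubstituted alkenyl group is assumed to act as the large substituent; if the opposite sense is found, the enantiomeric catalyst is used.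

**Step 1**
Reactants: 1 pent-1-en-4-yne; 2 2-(phenylthio)acetyl chloride
Product: 4 (E)-4-methyl-1-(phenylthio)hepta-3,6-dien-2-one, via alkenylalane 3 (not isolated)
Conditions: Me3Al, Cp2ZrCl2 (cat.), CH2Cl2, 0 °C to rt; then 2, Pd(PPh3)4 (cat.), THF, 0 °C
Reagents that add atoms: trimethylaluminium, C[Al](C)C
Why: Negishi carboalumination adds CH3 and Al syn across the alkyne with Al on the terminal carbon, which fixes the (E) trisubstituted olefin, and the alkenylalane is then acylated by 2 with retention under Pd catalysis.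

**Step 2**
Reactants: 4 (E)-4-methyl-1-(phenylthio)hepta-3,6-dien-2-one
Product: 5 (2S,3E)-4-methyl-1-(phenylthio)hepta-3,6-dien-2-ol
Conditions: (S)-2-methyl-CBS-oxazaborolidine (cat.), catecholborane, toluene, −78 °C
Reagents that add atoms: none
Why: Corey–Bakshi–Shibata reduction, in which the ketone binds with the larger alkenyl group away from the catalyst, should give the (S)-carbinol (C11), the only stereocentre carried into the Claisen step.

**Step 3**
Reactants: 5 (2S,3E)-4-methyl-1-(phenylthio)hepta-3,6-dien-2-ol; 6 3,3-dimethylpent-4-enoic acid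
Product: 7 (2S,3E)-4-methyl-1-(phenylthio)hepta-3,6-dien-2-yl 3,3-dimethylpent-4-enoate
Conditions: DCC, DMAP (cat.), CH2Cl2, 0 °C to rt
Reagents that add atoms: none
Why: Steglich esterification of a secondary allylic alcohol; no stereocentre is touched.

**Step 4**
Reactants: 7 (2S,3E)-4-methyl-1-(phenylthio)hepta-3,6-dien-2-yl 3,3-dimethylpent-4-enoate
Product: 10 (2R,3S,4E)-3-allyl-3-methyl-2-(2-methylbut-3-en-2-yl)-6-(phenylthio)hex-4-enoic acid, via silyl ketene acetal 8 (not isolated), via trimethylsilyl ester 9 (not isolated)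
Conditions: LiN(iPr)2, THF/DMPU, −78 °C; TMSCl; −78 °C to 50 °C; aq. HCl work-up
Reagents that add atoms: none
Why: Ireland–Claisen rearrangement, in which enolisation with DMPU should give the (Z)-silyl ketene acetal and a chair transition state with CH2SPh equatorial transfers the C11 configuration to C5 and C10 (C6 trans to C9) while forming the C5–C10 bond and the (E)-C9=C11 olefin.

**Step 5**
Reactants: 10 (2R,3S,4E)-3-allyl-3-methyl-2-(2-methylbut-3-en-2-yl)-6-(phenylthio)hex-4-enoic acid
Product: 11 (2R,3S,4E)-3-allyl-3-methyl-2-(2-methylbut-3-en-2-yl)-6-(phenylthio)hex-4-en-1-ol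
Conditions: LiAlH4, THF, reflux
Reagents that add atoms: none
Why: LiAlH4 reduction of the hindered carboxylic acid to the primary alcohol (C6); the sulfide and the olefins are inert.

**Step 6**
Reactants: 11 (2R,3S,4E)-3-allyl-3-methyl-2-(2-methylbut-3-en-2-yl)-6-(phenylthio)hex-4-en-1-ol
Product: 12 (2R,3S,4E)-3-allyl-3-methyl-2-(2-methylbut-3-en-2-yl)-6-(phenylsulfonyl)hex-4-en-1-ol
Conditions: (NH4)6Mo7O24·4H2O (cat.), 30% aq. H2O2, EtOH, 0 °C to rt
Reagents that add atoms: hydrogen peroxide, OO
Why: molybdate-catalysed peroxide oxidation of the sulfide to the sulfone is chemoselective over isolated olefins; the sulfone later serves as the radical leaving group and deactivates C9=C11 toward OsO4.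

**Step 7**
Reactants: 12 (2R,3S,4E)-3-allyl-3-methyl-2-(2-methylbut-3-en-2-yl)-6-(phenylsulfonyl)hex-4-en-1-ol
Product: 13 (2R,3S,4E)-3-allyl-1-iodo-3-methyl-2-(2-methylbut-3-en-2-yl)-6-(phenylsulfonyl)hex-4-ene
Conditions: I2, PPh3, imidazole, toluene/MeCN, rt to 60 °C
Reagents that add atoms: iodine, II
Why: Appel-type iodination (SN2 at the primary C6 carbon) gives the radical precursor; the stereocentres are not involved.

**Step 8**
Reactants: 13 (2R,3S,4E)-3-allyl-1-iodo-3-methyl-2-(2-methylbut-3-en-2-yl)-6-(phenylsulfonyl)hex-4-ene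
Product: 14 (1S,6R)-6-(iodomethyl)-1,5,5-trimethyl-1-[(E)-3-(phenylsulfonyl)prop-1-enyl]cyclohex-3-ene
Conditions: second-generation Grubbs catalyst (5 mol %), CH2Cl2 (dilute), 40 °C
Reagents that add atoms: none
Why: ring-closing metathesis, in which the Ru carbene loads at the allyl group and closes onto the vinyl group to give six-membered ring A with C2=C3, the only alternative closure onto C9=C11 being a cyclobutene.

**Step 9**
Reactants: 14 (1S,6R)-6-(iodomethyl)-1,5,5-trimethyl-1-[(E)-3-(phenylsulfonyl)prop-1-enyl]cyclohex-3-ene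
Product: 15 (1S,2R,4S,5S)-4-(iodomethyl)-3,3,5-trimethyl-5-[(E)-3-(phenylsulfonyl)prop-1-enyl]cyclohexane-1,2-diol
Conditions: OsO4 (cat.), NMO, acetone/H2O, 0 °C to rt
Reagents that add atoms: osmium tetroxide, O=[Os](=O)(=O)=O; N-methylmorpholine N-oxide, C[N+]1([O-])CCOCC1; water, O
Why: Upjohn dihydroxylation, a syn addition to the electron-richer ring olefin from the face opposite the C10 methyl and the C5 iodomethyl groups, should set C2 and C3 with both hydroxyls cis to the C10 alkenyl group, the allyl sulfone olefin being electron-poor and neopentyl.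

**Step 10**
Reactants: 15 (1S,2R,4S,5S)-4-(iodomethyl)-3,3,5-trimethyl-5-[(E)-3-(phenylsulfonyl)prop-1-enyl]cyclohexane-1,2-diol
Product: 16 (1S,2R,4S,5S)-4-(iodomethyl)-3,3,5-trimethyl-5-[(E)-3-(phenylsulfonyl)prop-1-enyl]cyclohexane-1,2-diyl diacetate
Conditions: Ac2O, pyridine, DMAP (cat.), CH2Cl2, rt
Reagents that add atoms: acetic anhydride, CC(=O)OC(C)=O
Why: DMAP-catalysed acetylation of both secondary hydroxyls installs the acetates of the target.

**Step 11**
Reactants: 16 (1S,2R,4S,5S)-4-(iodomethyl)-3,3,5-trimethyl-5-[(E)-3-(phenylsulfonyl)prop-1-enyl]cyclohexane-1,2-diyl diacetate; 17 propyne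
Product: 18 (2S,3R,5S,9R,10R)-13,14,15,16-tetranorlabda-7,11-diene-2,3-diyl diacetate
Conditions: propyne (excess, condensed), Bu3SnSnBu3, benzene, hν (sunlamp), sealed tube, 30 °C
Reagents that add atoms: none
Why: Proposed new method: in a hydride-free radical chain Bu3Sn• (from photolysis of the ditin) abstracts iodine from C6, the primary C6 radical adds to the unsubstituted terminus of propyne (C6–C7), the rapidly inverting α-methylvinyl radical at C8 attacks C9 of the (E)-allyl sulfone (C8–C9), and β-scission of the C12–S bond releases PhSO2•, which regenerates Bu3Sn• from the ditin; the closest known reaction types are ditin-mediated radical allylation of alkyl iodides with allyl sulfones and radical annulation by alkyne addition followed by vinyl radical cyclisation. Ring B closes in the 6-exo-trig mode with the C7=C8 olefin inside the new ring. The new stereocentre C9 is set by a chair-like transition state on the trans-diequatorial C5 and C10 substituents of ring A, in which the C9=C11 bond lies pseudo-equatorial, so H9 ends anti to the axial C10 methyl (trans-decalin). The step needs addition to propyne to precede every other fate of the C6 radical, which is secured because no hydrogen donor is present and direct closure onto C9=C11 would require a 4-exo or 5-endo mode. Regioselectivity at propyne follows from attack at the unhindered CH terminus, and 6-exo closure of the pre-organised vinyl radical should outrun its addition to a second alkyne.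

**Step 12**
Reactants: 19 tert-butyl acetoacetate
Product: 20 tert-butyl (E)-3-(trifluoromethylsulfonyloxy)but-2-enoate
Conditions: Tf2O, aq. Me4NOH, hexanes, 5 °C
Reagents that add atoms: trifluoromethanesulfonic anhydride, O=S(=O)(OS(=O)(=O)C(F)(F)F)C(F)(F)F
Why: O-triflation of the β-keto ester enolate; with the non-chelating tetramethylammonium counter-ion the (E)-enol triflate (OTf trans to the ester) should form.

**Step 13**
Reactants: 18 (2S,3R,5S,9R,10R)-13,14,15,16-tetranorlabda-7,11-diene-2,3-diyl diacetate; 20 tert-butyl (E)-3-(trifluoromethylsulfonyloxy)but-2-enoate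
Product: 22 tert-butyl (2S,3R,5S,9R,10S,13E)-2,3-diacetoxylabda-7,13-dien-15-oate, via B-alkyl-9-BBN adduct 21 (not isolated)
Conditions: 9-BBN, THF, rt; then 20, Pd(dppf)Cl2 (cat.), aq. K3PO4, DMF, rt
Reagents that add atoms: none
Why: anti-Markovnikov hydroboration of the monosubstituted vinyl group with 9-BBN (C7=C8 is inert) followed by B-alkyl Suzuki–Miyaura coupling, which proceeds with retention at the enol triflate and so gives the (13E) olefin.

**Step 14**
Reactants: 22 tert-butyl (2S,3R,5S,9R,10S,13E)-2,3-diacetoxylabda-7,13-dien-15-oate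
Product: 24 (2S,3R,5S,9R,10S,13E)-2,3-diacetoxylabda-7,13-dien-15-oic acid (target), via trimethylsilyl ester 23 (not isolated)
Conditions: TMSOTf, 2,6-lutidine, CH2Cl2, 0 °C; then H2O
Reagents that add atoms: none
Why: silyl triflate-mediated cleavage of the tert-butyl ester (loss of isobutene, then hydrolysis of the silyl ester) under non-protic conditions that spare the acetates and the trisubstituted olefin.

**Compound list**
1 | pent-1-en-4-yne | C#CCC=C | starting material
2 | 2-(phenylthio)acetyl chloride | O=C(Cl)CSc1ccccc1 | starting material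
3 | (E)-dimethyl(2-methylpenta-1,4-dien-1-yl)alane | C[Al](C)/C=C(\C)CC=C | intermediate
4 | (E)-4-methyl-1-(phenylthio)hepta-3,6-dien-2-one | O=C(CSc1ccccc1)/C=C(\C)CC=C | intermediate
5 | (2S,3E)-4-methyl-1-(phenylthio)hepta-3,6-dien-2-ol | O[C@H](CSc1ccccc1)/C=C(\C)CC=C | intermediate
6 | 3,3-dimethylpent-4-enoic acid | C=CC(C)(C)CC(=O)O | starting material
7 | (2S,3E)-4-methyl-1-(phenylthio)hepta-3,6-dien-2-yl 3,3-dimethylpent-4-enoate | C=CC(C)(C)CC(=O)O[C@H](CSc1ccccc1)/C=C(\C)CC=C | intermediate
8 | (Z)-O-trimethylsilyl ketene acetal of 7 (CMe2 group cis to OSiMe3) | C=CC(C)(C)/C=C(\O[Si](C)(C)C)O[C@H](CSc1ccccc1)/C=C(\C)CC=C | intermediate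
9 | trimethylsilyl ester of 10 | C[Si](C)(C)OC(=O)[C@H](C(C)(C)C=C)[C@@](C)(CC=C)/C=C/CSc1ccccc1 | intermediate
10 | (2R,3S,4E)-3-allyl-3-methyl-2-(2-methylbut-3-en-2-yl)-6-(phenylthio)hex-4-enoic acid | OC(=O)[C@H](C(C)(C)C=C)[C@@](C)(CC=C)/C=C/CSc1ccccc1 | intermediate
11 | (2R,3S,4E)-3-allyl-3-methyl-2-(2-methylbut-3-en-2-yl)-6-(phenylthio)hex-4-en-1-ol | OC[C@H](C(C)(C)C=C)[C@@](C)(CC=C)/C=C/CSc1ccccc1 | intermediate
12 | (2R,3S,4E)-3-allyl-3-methyl-2-(2-methylbut-3-en-2-yl)-6-(phenylsulfonyl)hex-4-en-1-ol | OC[C@H](C(C)(C)C=C)[C@@](C)(CC=C)/C=C/CS(=O)(=O)c1ccccc1 | intermediate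
13 | (2R,3S,4E)-3-allyl-1-iodo-3-methyl-2-(2-methylbut-3-en-2-yl)-6-(phenylsulfonyl)hex-4-ene | IC[C@H](C(C)(C)C=C)[C@@](C)(CC=C)/C=C/CS(=O)(=O)c1ccccc1 | intermediate
14 | (1S,6R)-6-(iodomethyl)-1,5,5-trimethyl-1-[(E)-3-(phenylsulfonyl)prop-1-enyl]cyclohex-3-ene | C1C=CC(C)(C)[C@@H](CI)[C@]1(C)/C=C/CS(=O)(=O)c1ccccc1 | intermediate
15 | (1S,2R,4S,5S)-4-(iodomethyl)-3,3,5-trimethyl-5-[(E)-3-(phenylsulfonyl)prop-1-enyl]cyclohexane-1,2-diol | C1[C@H](O)[C@H](O)C(C)(C)[C@@H](CI)[C@]1(C)/C=C/CS(=O)(=O)c1ccccc1 | intermediate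
16 | (1S,2R,4S,5S)-4-(iodomethyl)-3,3,5-trimethyl-5-[(E)-3-(phenylsulfonyl)prop-1-enyl]cyclohexane-1,2-diyl diacetate | C1[C@H](OC(C)=O)[C@H](OC(C)=O)C(C)(C)[C@@H](CI)[C@]1(C)/C=C/CS(=O)(=O)c1ccccc1 | intermediate
17 | propyne | CC#C | starting material
18 | (2S,3R,5S,9R,10R)-13,14,15,16-tetranorlabda-7,11-diene-2,3-diyl diacetate | CC(=O)O[C@H]1C[C@@]2(C)[C@H](C=C)C(C)=CC[C@@H]2C(C)(C)[C@H]1OC(C)=O | intermediate
19 | tert-butyl acetoacetate | CC(=O)CC(=O)OC(C)(C)C | starting material
20 | tert-butyl (E)-3-(trifluoromethylsulfonyloxy)but-2-enoate | CC(C)(C)OC(=O)/C=C(\C)OS(=O)(=O)C(F)(F)F | intermediate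
21 | B-alkyl-9-BBN adduct of 18 (boron on C12) | CC(=O)O[C@H]1C[C@@]2(C)[C@H](CCB3C4CCCC3CCC4)C(C)=CC[C@@H]2C(C)(C)[C@H]1OC(C)=O | intermediate
22 | tert-butyl (2S,3R,5S,9R,10S,13E)-2,3-diacetoxylabda-7,13-dien-15-oate | CC(=O)O[C@H]1C[C@@]2(C)[C@H](CC/C(C)=C/C(=O)OC(C)(C)C)C(C)=CC[C@@H]2C(C)(C)[C@H]1OC(C)=O | intermediate
23 | trimethylsilyl ester of 24 | CC(=O)O[C@H]1C[C@@]2(C)[C@H](CC/C(C)=C/C(=O)O[Si](C)(C)C)C(C)=CC[C@@H]2C(C)(C)[C@H]1OC(C)=O | intermediate
24 | (2S,3R,5S,9R,10S,13E)-2,3-diacetoxylabda-7,13-dien-15-oic acid | CC(=O)O[C@H]1C[C@@]2(C)[C@H](CC/C(C)=C/C(=O)O)C(C)=CC[C@@H]2C(C)(C)[C@H]1OC(C)=O | target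

**Step count:** 14 steps in total; longest linear sequence 13 steps (steps 1–11, 13, 14).

**Steps most likely to fail**

Step 11 (labelled). The C6 radical may be lost to chain termination before it adds to the unactivated alkyne, or the vinyl radical may add to a second propyne instead of closing the ring. The fallback sets out from iodide 16 and divides the annulation into known reactions. Radical alkynylation of 16 with 1-(phenylsulfonyl)prop-1-yne (Bu3SnSnBu3, hν) should give the 2-butynyl compound F1. Hydrozirconation with Cp2Zr(H)Cl, which places zirconium on the methyl-bearing carbon, followed by I2 should give the vinyl iodide F2. Slow addition of Bu3SnH with AIBN then generates the same C8 vinyl radical, which closes 6-exo onto the allyl sulfone with loss of the sulfonyl radical, and the route is rejoined at 18.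

Step 9. Facial selectivity of osmylation may be poor in the conformationally mobile monocycle, and the C9=C11 olefin may compete. The fallback sets out from 14 and moves the oxygenation to the rigid trans-decalin. Compound 14 is taken through the conditions of step 11 to the triene F3 and through those of step 13 to the ester F4. mCPBA should epoxidise the trisubstituted C7=C8 olefin selectively from the face opposite the C10 methyl, giving the epoxide F5. OsO4/NMO then dihydroxylates C2=C3 from the face opposite the axial C10 and C4 methyl groups, giving the diol F6, and acetylation gives the diacetate F7. Deoxygenation of the epoxide with WCl6/n-BuLi restores C7=C8 and rejoins the route at 22.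

Step 4. Control of the ketene acetal geometry may be incomplete, or chair and boat pathways may compete in this congested rearrangement; either erodes the C5/C10 relative configuration. The fallback sets out from 1 and 2 and uses the complementary pairing of a (Z)-allylic alcohol with the (E)-silyl ketene acetal, which forms in THF without additive. Acyl Sonogashira coupling of 1 with 2 (PdCl2(PPh3)2, CuI, Et3N) should give the ynone F8. Asymmetric transfer hydrogenation (RuCl[(S,S)-TsDPEN](p-cymene), HCO2H/Et3N) should give the (R)-propargylic alcohol F9. Iron-catalysed syn methylmagnesiation (MeMgBr, Fe(acac)3) should give the (Z)-allylic alcohol F10, and Steglich esterification with 6 gives the ester F11. Ireland–Claisen rearrangement of F11 (LiN(iPr)2, THF, TMSCl) then converges on acid 10.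

**Further compounds**
F1 | step 11 | diacetate 16 with the CH2I group replaced by a but-2-ynyl group | C1[C@H](OC(C)=O)[C@H](OC(C)=O)C(C)(C)[C@@H](CC#CC)[C@]1(C)/C=C/CS(=O)(=O)c1ccccc1
F2 | step 11 | diacetate 16 with the CH2I group replaced by an (E)-3-iodobut-2-enyl group | C1[C@H](OC(C)=O)[C@H](OC(C)=O)C(C)(C)[C@@H](C/C=C(\C)I)[C@]1(C)/C=C/CS(=O)(=O)c1ccccc1
F3 | step 9 | 13,14,15,16-tetranorlabda-2,7,11-triene (C5, C9, C10 as in 18) | C1=CC(C)(C)[C@H]2CC=C(C)[C@@H](C=C)[C@]2(C)C1
F4 | step 9 | tert-butyl (13E)-labda-2,7,13-trien-15-oate (C5, C9, C10 as in 22) | C1=CC(C)(C)[C@H]2CC=C(C)[C@@H](CC/C(C)=C/C(=O)OC(C)(C)C)[C@]2(C)C1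
F5 | step 9 | 7,8-epoxide of F4 (oxygen on the face opposite the C10 methyl) | C1=CC(C)(C)[C@H]2C[C@@H]3O[C@]3(C)[C@@H](CC/C(C)=C/C(=O)OC(C)(C)C)[C@]2(C)C1
F6 | step 9 | tert-butyl (13E)-7,8-epoxy-2,3-dihydroxylabd-13-en-15-oate (C2, C3 as in 22) | O[C@H]1C[C@@]2(C)[C@H](CC/C(C)=C/C(=O)OC(C)(C)C)[C@@]3(C)O[C@H]3C[C@@H]2C(C)(C)[C@H]1O
F7 | step 9 | tert-butyl (13E)-2,3-diacetoxy-7,8-epoxylabd-13-en-15-oate | CC(=O)O[C@H]1C[C@@]2(C)[C@H](CC/C(C)=C/C(=O)OC(C)(C)C)[C@@]3(C)O[C@H]3C[C@@H]2C(C)(C)[C@H]1OC(C)=O
F8 | step 4 | 1-(phenylthio)hept-6-en-3-yn-2-one | O=C(CSc1ccccc1)C#CCC=C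
F9 | step 4 | (R)-1-(phenylthio)hept-6-en-3-yn-2-ol | O[C@@H](CSc1ccccc1)C#CCC=C
F10 | step 4 | (2R,3Z)-4-methyl-1-(phenylthio)hepta-3,6-dien-2-ol | O[C@@H](CSc1ccccc1)/C=C(/C)CC=C
F11 | step 4 | (2R,3Z)-4-methyl-1-(phenylthio)hepta-3,6-dien-2-yl 3,3-dimethylpent-4-enoate | C=CC(C)(C)CC(=O)O[C@@H](CSc1ccccc1)/C=C(/C)CC=C
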